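The earlier runs and the new flask were computed for substances that don't exist; the scatter is artificial.

| flask | starting complex | incoming ligand | leaving ligand | remark | time |
|---|---|---|---|---|---|
| winter | 20 mM | 20 mM | 10 mM | the very flask that is asked about, followed so far |  |
| midnight | 20 mM | 13 mM | 10 mM | run made earlier |  |
| flask | 20 mM | 20.0 mM | 10.0 mM |  | 4.0 d |

- winter (time / h: side product / %, complex with two exchanged / %, starting complex / %): 1.33: 31, 0, 55; 4.00: 58, 1, 42; 6.00: 62, 3, 37; 10.0: 64, 2, 33; 15.0: 66, 2, 34; 20.0: 66, 3, 32
- midnight (time / d: side product / %, complex with two exchanged / %, starting complex / %): 0.208: 45, 1, 45; 0.500: 54, 3, 46; 1.04: 52, 0, 47; 1.67: 55, 1, 44; 2.00: 55, 1, 45; 3.00: 54, 4, 43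

(scatter of a reading: 2 percentage points)

1. why nothing more happens at 4.0 d, or that something still does (all of the starting complex has reacted / it is still moving / the incoming ligand has run out first)
2. the side product standing at 4.0 d, as a percentage of the starting complex charged
3. amount of complex with two exchanged if the flask were left three thousand times as long, in percent of the starting complex charged

- percent here means starting complex units held: one side product counts as two
- what was read earlier has a scatter of 2 percentage points, one standard deviation
- the reaction counts as stopped when no species that holds the starting complex changes by six tenths of a point or more over the second half of the time

- You asked for a quick number, so I began with the side product: the winter run, which is your flask, read 66% at 20.0 h, and the midnight run read 54% at 3.00 d, each flat by then with starting complex still present.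
- The winter run gave 0.330 side products per incoming ligand charged; I called this the ligand yield, c(side product) formed over c(incoming ligand) charged, with a side product counted as two units of starting complex.
- I set the zero of the scale at a yield of 1, where each incoming ligand ends in one side product, and the winter run stood below it.
- The midnight run, charged with less incoming ligand, gave a higher yield of 0.415, so I suspected an unseen consumer of incoming ligand that gained ground as the charge rose.
- I therefore named the incoming ligand as the charge that ended first, and for the winter flask I committed to 66% of side product and to complex with two exchanged staying near its last reading of 3%, within the scatter of 2 percentage points.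
- Your forecast gave 65% of side product and 50% of complex with two exchanged for the very long wait, and it said it is still moving, on the ground that “that scatter could hide a slow creep”; we nearly agreed on the side product and parted on the other two.
- The flask gave 65.1% at 4.0 d and 0.761% for the very long wait, and the stop was that the incoming ligand has run out first: this limiting reagent had 0% left at 4.00 d.

    starting complex + incoming ligand → leaving ligand + complex with one exchanged (k = 0.0170 M⁻¹ s⁻¹)
    complex with one exchanged + incoming ligand → leaving ligand + complex with two exchanged (k = 0.00270 M⁻¹ s⁻¹)
    2 incoming ligand → self-condensation product (k = 0.0390 M⁻¹ s⁻¹)
    starting complex + complex with one exchanged → side product (k = 0.0170 M⁻¹ s⁻¹)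

- The self-condensation product stood at 6.59 mM at 4.00 d, with two incoming ligand in each. The ligand yield of this flask came to 0.326, and the neighbour charged with 5.0 mM of incoming ligand, at 32.0% of side product, had a yield of 0.641.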